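**Retrosynthetic overview**

- The chain CH–CO2H is carried to the end as an S-ethyl thioester. The malate C1–O ester comes from regioselective opening of O-trifluoroacetyl-D-malic anhydride by the chain's primary alcohol.
- The only ring, the γ-lactone, is closed as in the biosynthesis of the spiculisporic acids: the tertiary hydroxyl of an alkyl-homocitrate-type aldol adduct attacks the γ-carboxyl.
- The aldol adduct is cut at the quaternary C–CH bond, the bond the enzyme makes from an acyl thioester and 2-oxoglutarate. The partners are the (Z)-silyl ketene thioacetal of S-ethyl 12-hydroxydodecanethioate and di-tert-butyl 2-oxoglutarate. One chiral tin catalyst sets both stereocentres (anti), and aldol, lactonisation and ester cleavage run in one flask.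
- Building blocks: 12-hydroxydodecanoic acid, 2-oxoglutaric acid, D-malic acid. Ring order: a single ring, formed in the key step.

Assumption: the target is taken exactly as drawn, (R) at the malate carbinol (a D-malate unit), (R) at the chain CH bearing CO2H and (S) at the quaternary lactone carbon, and step 4 uses the enantiomer of [Sn(Ph-pybox)](OTf)2 that delivers the enolsilane to the si face of the 2-keto ester (a test run shows the sense, and both enantiomers of the ligand are commercial).

**Route**

Step 1
Reactants: 1 12-hydroxydodecanoic acid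
Product: 3 S-ethyl 12-hydroxydodecanethioate, via acyl imidazole 2 (not isolated)
Conditions: CDI (1.05 equiv), THF, rt, 45 min; then EtSH (3 equiv), rt, 12 h
Reagents that add atoms: ethanethiol, CCS
Why: The carboxylic acid reacts with CDI far faster than the alcohol does, and the soft thiol then outcompetes the remote primary hydroxyl for the acyl imidazole (CDI-mediated thioesterification), so no hydroxyl protection is needed and no stereocentre is involved.

Step 2
Reactants: 3 S-ethyl 12-hydroxydodecanethioate
Product: 5 (Z)-1-(ethylsulfanyl)-1,12-bis(trimethylsilyloxy)dodec-1-ene, via O-silyl thioester 4 (not isolated)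
Conditions: TMSCl (3 equiv), LiN(i-Pr)2 (LDA, commercial solution, 2.3 equiv), THF, −78 °C (3 added last), then rt; pentane, filtration under Ar, used crude
Reagents that add atoms: chlorotrimethylsilane, C[Si](C)(C)Cl
Why: The alkoxide is silylated at once under the internal quench, and kinetic deprotonation of the thioester by LDA in THF (Ireland-type chair transition state) followed by O-silylation gives the (Z)-silyl ketene thioacetal with the chain cis to sulfur.

Step 3
Reactants: 6 2-oxoglutaric acid
Product: 7 di-tert-butyl 2-oxopentanedioate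
Conditions: tert-butyl 2,2,2-trichloroacetimidate (4 equiv), CH2Cl2–cyclohexane, rt, 16 h
Reagents that add atoms: tert-butyl 2,2,2-trichloroacetimidate, CC(C)(C)OC(=N)C(Cl)(Cl)Cl
Why: Each carboxylic acid protonates the imidate and captures the tert-butyl cation under near-neutral conditions (trichloroacetimidate esterification), which leaves the sensitive 2-keto group untouched.

Step 4
Reactants: 5 (Z)-1-(ethylsulfanyl)-1,12-bis(trimethylsilyloxy)dodec-1-ene, 7 di-tert-butyl 2-oxopentanedioate
Product: 10 (2S)-2-[(1R)-1-(ethylsulfanylcarbonyl)-11-hydroxyundecyl]-5-oxooxolane-2-carboxylic acid, via silylated aldol adduct 8 (not isolated), via hydroxy diacid 9 (not isolated)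
Conditions: [Sn(Ph-pybox)](OTf)2 (10 mol %, from Sn(OTf)2 and 2,6-bis(4-phenyl-4,5-dihydro-1,3-oxazol-2-yl)pyridine, whichever enantiomer leads to 10), 5 (1.3 equiv), CH2Cl2, −78 °C, 24 h; then TFA–H2O (20:1) added, 0 °C to rt, 6 h; NaHCO3 extraction, re-acidification to pH 2
Reagents that add atoms: none
Why: Proposed new method: the closest known reaction is the anti-selective Mukaiyama aldol of thioester-derived (Z)-silyl ketene acetals with pyruvate esters under pybox-ligated Sn(OTf)2, here extended to a 2-oxoglutarate diester and telescoped with acid; divalent tin held by the C2-symmetric ligand binds the ketone and the adjacent ester carbonyl as a five-membered chelate, the enolsilane attacks the open si face of the ketone through an open antiperiplanar transition state (anti, giving (S) at the new quaternary carbon and (R) at the neighbouring CH in one event), silyl transfer turns the catalyst over, and TFA then removes both silyl groups and both tert-butyl esters so that the tertiary γ-hydroxy acid closes to the five-membered lactone, the same C–C bond formation and lactonisation by which an acyl thioester and 2-oxoglutarate are joined in the biosynthesis.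

Step 5
Reactants: 10 (2S)-2-[(1R)-1-(ethylsulfanylcarbonyl)-11-hydroxyundecyl]-5-oxooxolane-2-carboxylic acid, 11 D-malic acid
Product: 14 (2S)-2-[(1R)-11-{[(2R)-3-carboxy-2-hydroxypropanoyl]oxy}-1-(ethylsulfanylcarbonyl)undecyl]-5-oxooxolane-2-carboxylic acid, via trifluoroacetoxy anhydride 12 (not isolated), via trifluoroacetate ester 13 (not isolated)
Conditions: 11 (3 equiv), (CF3CO)2O (neat), 0 °C to rt, 2 h, evaporation; then 10, THF, rt, 16 h; then H2O, rt, 1 h
Reagents that add atoms: none
Why: Trifluoroacetic anhydride turns D-malic acid into its O-trifluoroacetyl cyclic anhydride, whose carbonyl next to the trifluoroacetoxy-bearing carbon is the more electrophilic, so the primary alcohol opens it to the 1-ester 4-acid (regioselective anhydride alcoholysis) without touching the malate stereocentre, and the labile trifluoroacetate is hydrolysed by water.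

Step 6
Reactants: 14 (2S)-2-[(1R)-11-{[(2R)-3-carboxy-2-hydroxypropanoyl]oxy}-1-(ethylsulfanylcarbonyl)undecyl]-5-oxooxolane-2-carboxylic acid
Product: 15 (2S)-2-[(1R)-1-carboxy-11-{[(2R)-3-carboxy-2-hydroxypropanoyl]oxy}undecyl]-5-oxooxolane-2-carboxylic acid
Conditions: AgNO3 (3 equiv), THF–H2O (4:1), rt to 40 °C, dark; dilute HCl, filtration, C18 chromatography
Reagents that add atoms: water, O
Why: Monovalent silver binds the soft sulfur and activates only the thioester toward water (silver-promoted thioester hydrolysis) under base-free conditions, so the lactone, the malate ester and the epimerisable CH centre are left alone.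

**Compound list**

1 | 12-hydroxydodecanoic acid | OCCCCCCCCCCCC(=O)O | starting material
2 | 1-(12-hydroxydodecanoyl)imidazole | OCCCCCCCCCCCC(=O)n1ccnc1 | intermediate
3 | S-ethyl 12-hydroxydodecanethioate | CCSC(=O)CCCCCCCCCCCO | intermediate
4 | S-ethyl 12-(trimethylsilyloxy)dodecanethioate | CCSC(=O)CCCCCCCCCCCO[Si](C)(C)C | intermediate
5 | (Z)-1-(ethylsulfanyl)-1,12-bis(trimethylsilyloxy)dodec-1-ene (chain cis to S) | CCS/C(O[Si](C)(C)C)=C\CCCCCCCCCCO[Si](C)(C)C | intermediate
6 | 2-oxoglutaric acid (2-oxopentanedioic acid) | O=C(O)CCC(=O)C(=O)O | starting material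
7 | di-tert-butyl 2-oxopentanedioate | CC(C)(C)OC(=O)CCC(=O)C(=O)OC(C)(C)C | intermediate
8 | di-tert-butyl (2S)-2-[(1R)-1-(ethylsulfanylcarbonyl)-11-(trimethylsilyloxy)undecyl]-2-(trimethylsilyloxy)pentanedioate | C[Si](C)(C)OCCCCCCCCCC[C@@H](C(=O)SCC)[C@](O[Si](C)(C)C)(C(=O)OC(C)(C)C)CCC(=O)OC(C)(C)C | intermediate
9 | (2S)-2-[(1R)-1-(ethylsulfanylcarbonyl)-11-hydroxyundecyl]-2-hydroxypentanedioic acid | OCCCCCCCCCC[C@@H](C(=O)SCC)[C@](O)(C(=O)O)CCC(=O)O | intermediate
10 | (2S)-2-[(1R)-1-(ethylsulfanylcarbonyl)-11-hydroxyundecyl]-5-oxooxolane-2-carboxylic acid | OCCCCCCCCCC[C@@H](C(=O)SCC)[C@]1(C(=O)O)CCC(=O)O1 | intermediate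
11 | D-malic acid, (2R)-2-hydroxybutanedioic acid | O=C(O)C[C@@H](O)C(=O)O | starting material
12 | (3R)-2,5-dioxooxolan-3-yl 2,2,2-trifluoroacetate | O=C1C[C@@H](OC(=O)C(F)(F)F)C(=O)O1 | intermediate
13 | (2S)-2-[(1R)-11-{[(2R)-3-carboxy-2-(trifluoroacetoxy)propanoyl]oxy}-1-(ethylsulfanylcarbonyl)undecyl]-5-oxooxolane-2-carboxylic acid | O=C(O)C[C@@H](OC(=O)C(F)(F)F)C(=O)OCCCCCCCCCC[C@@H](C(=O)SCC)[C@]1(C(=O)O)CCC(=O)O1 | intermediate
14 | (2S)-2-[(1R)-11-{[(2R)-3-carboxy-2-hydroxypropanoyl]oxy}-1-(ethylsulfanylcarbonyl)undecyl]-5-oxooxolane-2-carboxylic acid | O=C(O)C[C@@H](O)C(=O)OCCCCCCCCCC[C@@H](C(=O)SCC)[C@]1(C(=O)O)CCC(=O)O1 | intermediate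
15 | (2S)-2-[(1R)-1-carboxy-11-{[(2R)-3-carboxy-2-hydroxypropanoyl]oxy}undecyl]-5-oxooxolane-2-carboxylic acid | O=C(O)C[C@@H](O)C(=O)OCCCCCCCCCC[C@@H](C(=O)O)[C@]1(C(=O)O)CCC(=O)O1 | target

**Step count and risks**

Total steps: 6. Longest linear sequence: 5 (steps 1, 2, 4, 5, 6).

The three steps most likely to fail:

Step 4. The second ester of the 2-oxoglutarate may compete for tin and erode enantioselectivity, and the sense of induction has to be established by the test run above. The fallback sets out from 5 and 7 and comes back at 10; it gives up catalyst control of absolute configuration and resolves instead. The aldol is run with Sn(OTf)2 and the achiral ligand 2,6-bis(4,4-dimethyl-4,5-dihydro-1,3-oxazol-2-yl)pyridine, on the expectation that the anti preference comes from the tin-bound open transition state rather than from the chiral ligand. The same TFA treatment follows. This gives 10 as a racemate, so the mirror-image series forms alongside: di-tert-butyl (2R)-2-[(1S)-1-(ethylsulfanylcarbonyl)-11-(trimethylsilyloxy)undecyl]-2-(trimethylsilyloxy)pentanedioate F1 and (2R)-2-[(1S)-1-(ethylsulfanylcarbonyl)-11-hydroxyundecyl]-2-hydroxypentanedioic acid F2 in the flask, and (2R)-2-[(1S)-1-(ethylsulfanylcarbonyl)-11-hydroxyundecyl]-5-oxooxolane-2-carboxylic acid F3 after work-up. The racemic acid is treated with (R)-N,N-dimethyl-1-phenylethylamine in ethyl acetate–heptane; a tertiary amine is chosen so the thioester is not aminolysed. The two diastereomeric salts, the (R)-N,N-dimethyl-1-phenylethylammonium salt of 10 F4 and the (R)-N,N-dimethyl-1-phenylethylammonium salt of F3 F5, are separated by fractional crystallisation (F4 is taken from crystals or mother liquor, whichever holds it). Acidification of F4 with dilute HCl and extraction returns 10.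

Step 6. The thioester sits next to a quaternary carbon and may resist silver-promoted hydrolysis, or the acid set free may start to cleave the malate ester on long heating. The fallback sets out from 14 and comes back at 15; it replaces hydrolysis by reduction and re-oxidation. Fukuyama reduction (Et3SiH, 10 % Pd/C, acetone, rt) gives the aldehyde (2S)-2-[(2R)-12-{[(2R)-3-carboxy-2-hydroxypropanoyl]oxy}-1-oxododecan-2-yl]-5-oxooxolane-2-carboxylic acid F6. It is oxidised at once under Pinnick conditions (NaClO2, NaH2PO4, 2-methylbut-2-ene, t-BuOH–H2O, 0 °C) to 15, before the α-centre can epimerise.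

Step 1. The free primary hydroxyl can compete with the thiol and give oligoesters. The fallback sets out from 1 and comes back at 3; it moves the thioester formation onto an ester with the hydroxyl masked in the flask. Fischer esterification (MeOH, cat. H2SO4, reflux) gives methyl 12-hydroxydodecanoate F7. Treatment with Me3Al and EtSH (3 equiv each, forming Me2AlSEt, CH2Cl2, 0 °C to rt) converts the hydroxyl into its aluminium alkoxide and the methyl ester into thioester 3, which is released on aqueous acidic work-up.

**Further compounds**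

F1 | step 4 | di-tert-butyl (2R)-2-[(1S)-1-(ethylsulfanylcarbonyl)-11-(trimethylsilyloxy)undecyl]-2-(trimethylsilyloxy)pentanedioate | C[Si](C)(C)OCCCCCCCCCC[C@H](C(=O)SCC)[C@@](O[Si](C)(C)C)(C(=O)OC(C)(C)C)CCC(=O)OC(C)(C)C
F2 | step 4 | (2R)-2-[(1S)-1-(ethylsulfanylcarbonyl)-11-hydroxyundecyl]-2-hydroxypentanedioic acid | OCCCCCCCCCC[C@H](C(=O)SCC)[C@@](O)(C(=O)O)CCC(=O)O
F3 | step 4 | (2R)-2-[(1S)-1-(ethylsulfanylcarbonyl)-11-hydroxyundecyl]-5-oxooxolane-2-carboxylic acid | OCCCCCCCCCC[C@H](C(=O)SCC)[C@@]1(C(=O)O)CCC(=O)O1
F4 | step 4 | (R)-N,N-dimethyl-1-phenylethylammonium (2S)-2-[(1R)-1-(ethylsulfanylcarbonyl)-11-hydroxyundecyl]-5-oxooxolane-2-carboxylate | OCCCCCCCCCC[C@@H](C(=O)SCC)[C@]1(C(=O)[O-])CCC(=O)O1.C[C@@H]([NH+](C)C)c1ccccc1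
F5 | step 4 | (R)-N,N-dimethyl-1-phenylethylammonium (2R)-2-[(1S)-1-(ethylsulfanylcarbonyl)-11-hydroxyundecyl]-5-oxooxolane-2-carboxylate | OCCCCCCCCCC[C@H](C(=O)SCC)[C@@]1(C(=O)[O-])CCC(=O)O1.C[C@@H]([NH+](C)C)c1ccccc1
F6 | step 6 | (2S)-2-[(2R)-12-{[(2R)-3-carboxy-2-hydroxypropanoyl]oxy}-1-oxododecan-2-yl]-5-oxooxolane-2-carboxylic acid | O=C(O)C[C@@H](O)C(=O)OCCCCCCCCCC[C@@H](C=O)[C@]1(C(=O)O)CCC(=O)O1
F7 | step 1 | methyl 12-hydroxydodecanoate | COC(=O)CCCCCCCCCCCO
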